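I decided to reckon this flask in L spent per D reacted and to leave the clock for last.

D 0.47 M; L 2.50 equiv; time 6.0 d

    G + L → Z + Q (k1 = 0.14 L mol⁻¹ h⁻¹)
    D ⇌ G, rate k2*(cs2 - [G]) while solid is left; crystals form when [G] > cs2 (cs2 = 0.051 M, k2 = 0.22 h⁻¹)
    L + Z ⇌ L.Z, settled at all times (K3 = 5700 L mol⁻¹)
    J ⇌ Q, rate k4*(cs4 - [Q]) while solid is left; crystals form when [Q] > cs4 (cs4 = 0.23 M, k4 = 1.0 h⁻¹)

- part of the D that has reacted (what has only dissolved counts as not reacted) at 6.0 d
- share of the unused L that is free and not bound as L.Z, at 6.0 d

- what is said of Q includes J
- D, J is a solid; its amount is given per volume of the solution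
- at the start none of D is in solution
- what has only dissolved of D counts as not reacted
- run time (flask): 6.0 d

The fastest rung was the balance of step 3. At the start K3[L] stood at 6700, so nearly all of Z went straight into L.Z. Dividing the rate at which L is lost by the rate of step 1 makes time drop out and leaves the toll, 2.00 L lost per D reacted: one L reacts and a second is bound.

Next came G. Its half-life by step 1, with L as charged, was 0.18 d, and step 2 closes its gap to saturation with a half-life of 0.131 d. Both are far shorter than the run of 6.0 d, so I took [G] to follow its supply.

Of these two, step 1 stood on the slower rung, though at the start they were of like size, 0.18 d against 0.131 d, and the half-life of G by step 1 lengthens as L is spent. The L charged pays for 1.25 times the D charged, so L is not the limiting reagent. Full conversion leaves a free share of 33.3%. There my reckoning stopped: it turns c into fr, but it gave me no c.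

The forecast put c at 94.4% (93.3% to 95.4%) and fr at 39.4% (38% to 41%), holding that “each Z formed ties up a second L”.

The simulation gave c = 94.3% and fr = 39.4%, with 5.7% of the D charged still there, solid or dissolved, at 6.00 d. With the toll, the charge less the toll times c, over the charge less c, turns that c into 39.4%, with no clock needed.

In the neighbour flask with 1.00 equiv of L, the toll caps reacted D at 0.500 of the D charged. From its c the toll gives a free share of 29.6%. The simulation gave that flask c = 41.3%, under the cap, and fr = 29.8%.

The numbers of this flask come from no measurement; the rest is arithmetic.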